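At late times the earlier runs stand level: grey reads 58 % at 12.0 h, amber 57 % and red 56 % at 10.0 h, although Z goes from 0.11 M to 0.24 M.

| setting | grey | amber | red | oak | maple | alder | birch |
|---|---|---|---|---|---|---|---|
| G | 0.16 M | 0.16 M | 0.16 M | 0.16 M | 0.16 M | 0.16 M | 0.16 M (fed, over 2.5 h) |
| E | 0.16 M | 0.16 M | 0.16 M | 0.160 M (fed, over 2.5 h) | 0.160 M | 0.160 M (in portions, 4, over 2.5 h) | 0.160 M |
| Z | 0.16 M | 0.11 M | 0.24 M | 0.160 M | 0.160 M | 0.160 M | 0.160 M |
| remark | run made earlier | run made earlier | run made earlier | all else is in the flask from the start; the feed brings no volume worth counting | everything together at the start | first portion at the start, last at 2.5 h | all else is in the flask from the start; the feed brings no volume worth counting |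
| time |  |  |  | 12 h | 12 h | 12 h | 12 h |

| run | time / h | X / % |
|---|---|---|
| grey | 1.00 | 11 |
| grey | 3.00 | 36 |
| grey | 6.00 | 50 |
| grey | 8.00 | 54 |
| grey | 12.0 | 58 |
| amber | 2.00 | 26 |
| amber | 4.00 | 42 |
| amber | 6.00 | 46 |
| amber | 8.00 | 57 |
| amber | 10.0 | 57 |
| red | 0.833 | 10 |
| red | 2.50 | 30 |
| red | 4.00 | 41 |
| red | 6.00 | 51 |
| red | 10.0 | 56 |

(readings scatter by 1.5 percentage points)

* which flask leads in amount of X, in percent of the G charged ("all alike" within 1.5 percentage points) (oak / maple / alder / birch / all alike)
* how much X is there at the end, in percent of the G charged: oak
* how much X is there at the end, in percent of the G charged: maple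
* how much X is there at the end, in percent of the G charged: alder
* how much X is there at the end, in percent of the G charged: birch

- the numbers in the tables scatter with a standard deviation of 1.5 percentage points
- reactions considered so far: G + E -> Q; G + Z -> L; E -> D; Q -> X; 2 E -> J

I keep the books on E, which I treat as the limiting reagent. A mole of E has two exits: into Q and on to X, or into a loss that I take as first order. Z barely moves the plateaus, so I drop it from this ledger as a small correction. In grey, with equal charges, the Q entry closes at 58 % of the E charged and the loss entry at 42.0 %.

At each moment the Q exit takes the share G/(G + a) of the E being spent. With equal charges and Z dropped, integrating until E is gone gives, in this ledger: G then left = a ln(G charged / G then left). The grey plateau therefore yields a = 0.0775 M. This a is the break-even level, the concentration of G at which G takes E as fast as E is lost.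

In this ledger the share depends on the level of G, not on how E is dosed, so I expect a slow dose of E to gain nothing and to leave G longer beside Z. Birch's feed needs 1.21 h to have delivered as much G as a, even with none consumed. I commit to maple near 58 % and leading, oak and alder below it, and birch lowest.

The forecast gives oak 61 %, maple 58 %, alder 60 % and birch 50 %, with oak leading, which differs from my order. On birch it says: “Birch lets E decay before G arrives”.

The flasks give oak 44.2 %, maple 56.6 %, alder 44.7 % and birch 17.0 %, so maple leads.

    G + E → Q (k = 0.00780 M⁻¹ s⁻¹)
    G + Z → L (k = 8.20 × 10⁻⁴ M⁻¹ s⁻¹)
    E → D (k = 4.90 × 10⁻⁴ s⁻¹)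
    Q → X (k = 9.20 × 10⁻⁵ s⁻¹)
    2 E → J (k = 2.80 × 10⁻⁴ M⁻¹ s⁻¹)

The largest single effect on the gap of 40 percentage points between maple and birch is the step E to D: in the run without it the gap is 11 points. Half of birch's capture is over by 0.589 h, earlier than the 1.21 h its feed needs to bring a. Birch's books pass 17.4 % of E through Q, so the share rule puts the effective level of G met by E in birch at 0.0163 M, lower than a. The neighbour of birch with 0.64 M of E passes 8.90 % of its charge through Q, which by the same first-order rule, with the E in J not counted apart, gives an effective level of 0.00757 M, half of birch's.

(All runs stem from a simulated flask with made-up constants; noise was put on by code.)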